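## Retrosynthetic overview

- Locants follow the name (3R,6E)-1-(2,4-dihydroxyphenyl)-3-ethenyl-3,7,11-trimethyldodeca-6,10-dien-1-one. The enabling feature is the quaternary carbon C3: it carries an ethenyl group and the C4–C5 ethano arm that ends at the C5–C6 bond. That arm is a second ethenyl group at a lower oxidation level, so C3 is a latent prochiral bis-ethenyl carbon.
- Key disconnection C5–C6: enantiotopic-group-selective anti-Markovnikov hydroalkenylation of an achiral bis-ethenyl amide (C10) with an (E)-alkenyl bromide (C9) under CuH/palladium dual catalysis. This forms C5–C6, sets C3 and carries the E-trisubstituted olefin through unchanged.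
- The diene amide comes from 3-methylpenta-2,4-dien-1-ol by Eschenmoser–Claisen rearrangement. The bromide comes from 6-methylhept-5-en-1-yne by zirconium-catalysed carboalumination and bromination.
- Endgame: the C1–aryl bond is made by adding a 2,4-bis(methoxymethoxy)phenyllithium to the dimethylamide, followed by acetal cleavage.
- No ring is formed in the route; the only ring, the resorcinol benzene ring, is bought as 4-bromoresorcinol.

Key step: step 5

Remark: the E isomer of the enynol is specified, but an E/Z mixture serves equally, because step 2 turns that olefin carbon into the symmetric bis-ethenyl carbon.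

Remark: the sense of enantiotopic-group selection in step 5 cannot be predicted from precedent; the enantiomer of DTBM-SEGPHOS that proves to favour the (3R)-amide is to be used.

## Route

Step 1
Reactants: 1 (2E)-3-methylpent-2-en-4-yn-1-ol
Product: 2 (2E)-3-methylpenta-2,4-dien-1-ol
Conditions: H2 (1 atm, stopped after 1.0 equiv), Pd/CaCO3 poisoned with Pb(OAc)2, quinoline, EtOAc, 0 °C to rt
Reagents that add atoms: none
Why: Lindlar semi-hydrogenation should stop at the diene because the terminal alkyne binds the poisoned palladium surface much more strongly than the olefins do.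

Step 2
Reactants: 2 (2E)-3-methylpenta-2,4-dien-1-ol; 3 N,N-dimethylacetamide dimethyl acetal
Product: 5 3-ethenyl-N,N,3-trimethylpent-4-enamide, via ketene N,O-acetal 4 (not isolated)
Conditions: 3 (3 equiv), xylenes, 140 °C, MeOH distilled off
Reagents that add atoms: N,N-dimethylacetamide dimethyl acetal, CC(OC)(OC)N(C)C
Why: Eschenmoser–Claisen rearrangement: alcohol exchange and loss of methanol give ketene N,O-acetal 4, whose [3,3]-sigmatropic shift should form the C2–C3 bond and a quaternary carbon that is achiral because it carries two identical ethenyl groups.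

Step 3
Reactants: 6 5-bromo-2-methylpent-2-ene; 7 lithium acetylide–ethylenediamine complex
Product: 8 6-methylhept-5-en-1-yne
Conditions: DMSO, 10 °C to rt
Reagents that add atoms: lithium acetylide–ethylenediamine complex, [Li+].[C-]#C.NCCN
Why: SN2 alkylation of an acetylide by an unhindered primary bromide in a dipolar aprotic solvent should outrun elimination.

Step 4
Reactants: 8 6-methylhept-5-en-1-yne; 9 trimethylaluminium; 10 N-bromosuccinimide
Product: 12 (1E)-1-bromo-2,6-dimethylhepta-1,5-diene, via alkenylalane 11 (not isolated)
Conditions: AlMe3 (2 equiv), Cp2ZrCl2 (20 mol %), CH2Cl2, 0 °C to rt; excess AlMe3 removed in vacuo; then NBS (1.3 equiv), THF, −30 to 0 °C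
Reagents that add atoms: trimethylaluminium, C[Al](C)C; N-bromosuccinimide, O=C1CCC(=O)N1Br
Why: Zirconium-catalysed Negishi carboalumination should add methyl and aluminium syn across the terminal alkyne with aluminium at the terminus, and bromodealumination with retention then fixes the E geometry, while the isolated trisubstituted olefin stays inert.

Step 5
Reactants: 5 3-ethenyl-N,N,3-trimethylpent-4-enamide; 12 (1E)-1-bromo-2,6-dimethylhepta-1,5-diene
Product: 13 (3R,6E)-3-ethenyl-N,N,3,7,11-pentamethyldodeca-6,10-dienamide
Conditions: 5 (2.0 equiv), 12 (1.0 equiv), Cu(OAc)2 (5 mol %), DTBM-SEGPHOS (5.5 mol %, whichever enantiomer gives 3R), [Pd(cinnamyl)Cl]2 (2.5 mol %), BrettPhos (5.5 mol %), MeSiH(OMe)2 (2 equiv), NaOSiMe3 (2 equiv), THF, 40 °C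
Reagents that add atoms: none
Why: Proposed new method: ligated CuH, formed from Cu(OAc)2, the bisphosphine and the silane, should add irreversibly across one of the two enantiotopic ethenyl groups of 5 with copper on the terminal carbon; the primary alkylcopper then transmetalates to the alkenylpalladium bromide that zerovalent palladium/BrettPhos forms from 12 by oxidative addition with retention of the E geometry, reductive elimination forms C5–C6, and NaOSiMe3 plus silane return CuH. The closest known reaction type is the dual CuH/palladium anti-Markovnikov hydroalkenylation and hydroarylation of unactivated terminal olefins with enol triflates and aryl bromides; new here are the alkenyl bromide partner and the use of the hydrocupration as a desymmetrizing event at a bis-ethenyl quaternary carbon. No ring is closed. The only new stereocentre, C3, is controlled by the chiral bisphosphine on copper, which must tell the two ethenyl groups apart through the size difference between the other two C3 substituents (methyl against the CH2C(=O)NMe2 arm) in the hydrocupration transition state; any second hydroalkenylation should consume the minor enantiomer of 13 faster and so raise the enantiomeric purity of the mono-adduct. The step needs anti-Markovnikov regioselectivity, secured by the neopentyl character of the internal ethenyl carbon next to C3; mono-functionalization, secured by the twofold excess of the cheap achiral diene; and chemoselectivity, secured by the inertness of trisubstituted olefins and of the tertiary amide towards CuH (the amide stands in for the aryl ketone, which CuH would reduce).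

Step 6
Reactants: 14 4-bromobenzene-1,3-diol; 15 chloromethyl methyl ether
Product: 16 1-bromo-2,4-bis(methoxymethoxy)benzene
Conditions: iPr2NEt (3 equiv), CH2Cl2, 0 °C to rt
Reagents that add atoms: chloromethyl methyl ether, COCCl
Why: Williamson-type O-alkylation of both phenols by the reactive chloromethyl ether under amine base should give the bis-acetal.

Step 7
Reactants: 13 (3R,6E)-3-ethenyl-N,N,3,7,11-pentamethyldodeca-6,10-dienamide; 16 1-bromo-2,4-bis(methoxymethoxy)benzene
Product: 19 (3R,6E)-1-[2,4-bis(methoxymethoxy)phenyl]-3-ethenyl-3,7,11-trimethyldodeca-6,10-dien-1-one, via aryllithium 17 (not isolated), via lithium hemiaminalate 18 (not isolated)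
Conditions: 16 (1.3 equiv), n-BuLi (1.25 equiv), THF, −78 °C, 20 min; then 13, −78 to 0 °C; H2O quench
Reagents that add atoms: none
Why: Bromine–lithium exchange gives aryllithium 17, held by the ortho acetal oxygen, and its acyl substitution on the dimethylamide should stop at the tetrahedral hemiaminalate 18, which releases the ketone only on aqueous work-up, so over-addition is avoided and C3 is untouched.

Step 8
Reactants: 19 (3R,6E)-1-[2,4-bis(methoxymethoxy)phenyl]-3-ethenyl-3,7,11-trimethyldodeca-6,10-dien-1-one
Product: 20 (3R,6E)-1-(2,4-dihydroxyphenyl)-3-ethenyl-3,7,11-trimethyldodeca-6,10-dien-1-one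
Conditions: 3 M aq HCl/MeOH (1:10), 40 °C
Reagents that add atoms: none
Why: Acid-catalysed acetal cleavage in methanol should free both phenols under conditions too mild to protonate the isolated olefins, and the quaternary centre cannot epimerize.

## Compound list

1 | (2E)-3-methylpent-2-en-4-yn-1-ol | C#C/C(C)=C/CO | starting material
2 | (2E)-3-methylpenta-2,4-dien-1-ol | C=C/C(C)=C/CO | intermediate
3 | N,N-dimethylacetamide dimethyl acetal (1,1-dimethoxy-N,N-dimethylethan-1-amine) | CC(OC)(OC)N(C)C | starting material
4 | N,N-dimethyl-1-{[(2E)-3-methylpenta-2,4-dien-1-yl]oxy}ethen-1-amine (ketene N,O-acetal) | C=C(N(C)C)OC/C=C(C)/C=C | intermediate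
5 | 3-ethenyl-N,N,3-trimethylpent-4-enamide (achiral, two ethenyl groups on C3) | C=CC(C)(C=C)CC(=O)N(C)C | intermediate
6 | 5-bromo-2-methylpent-2-ene | CC(C)=CCCBr | starting material
7 | lithium acetylide–ethylenediamine complex | [Li+].[C-]#C.NCCN | starting material
8 | 6-methylhept-5-en-1-yne | C#CCCC=C(C)C | intermediate
9 | trimethylaluminium | C[Al](C)C | starting material
10 | N-bromosuccinimide | O=C1CCC(=O)N1Br | starting material
11 | [(1E)-2,6-dimethylhepta-1,5-dien-1-yl]dimethylalane | C[Al](C)/C=C(\C)CCC=C(C)C | intermediate
12 | (1E)-1-bromo-2,6-dimethylhepta-1,5-diene | Br/C=C(\C)CCC=C(C)C | intermediate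
13 | (3R,6E)-3-ethenyl-N,N,3,7,11-pentamethyldodeca-6,10-dienamide | C=C[C@](C)(CC/C=C(\C)CCC=C(C)C)CC(=O)N(C)C | intermediate
14 | 4-bromobenzene-1,3-diol (4-bromoresorcinol) | Oc1ccc(Br)c(O)c1 | starting material
15 | chloromethyl methyl ether | COCCl | starting material
16 | 1-bromo-2,4-bis(methoxymethoxy)benzene | COCOc1ccc(Br)c(OCOC)c1 | intermediate
17 | [2,4-bis(methoxymethoxy)phenyl]lithium | [Li]c1ccc(OCOC)cc1OCOC | intermediate
18 | lithium (3R,6E)-1-[2,4-bis(methoxymethoxy)phenyl]-1-(dimethylamino)-3-ethenyl-3,7,11-trimethyldodeca-6,10-dien-1-olate (both C1 epimers) | C=C[C@](C)(CC/C=C(\C)CCC=C(C)C)CC([O-])(N(C)C)c1ccc(OCOC)cc1OCOC.[Li+] | intermediate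
19 | (3R,6E)-1-[2,4-bis(methoxymethoxy)phenyl]-3-ethenyl-3,7,11-trimethyldodeca-6,10-dien-1-one | C=C[C@](C)(CC/C=C(\C)CCC=C(C)C)CC(=O)c1ccc(OCOC)cc1OCOC | intermediate
20 | (3R,6E)-1-(2,4-dihydroxyphenyl)-3-ethenyl-3,7,11-trimethyldodeca-6,10-dien-1-one | C=C[C@](C)(CC/C=C(\C)CCC=C(C)C)CC(=O)c1ccc(O)cc1O | target

## Step count and risks

Total step count: 8. Longest linear sequence: 5 steps (steps 1, 2, 5, 7, 8 or steps 3, 4, 5, 7, 8).

**Step 5 (Proposed new method).** The catalyst may discriminate poorly between the two enantiotopic ethenyl groups. The second ethenyl group may also react, or the bromide may be lost to hydrodebromination or Heck-type alkenylation. The fallback uses known chemistry and sets out from compounds 5 and 12. Hydroboration of 5 (2 equiv) with 9-BBN (1 equiv, THF, 0 °C to rt) should give the racemic B-alkyl borane, rac-5-(9-borabicyclo[3.3.1]nonan-9-yl)-3-ethenyl-N,N,3-trimethylpentanamide F1, which is not isolated. B-alkyl Suzuki–Miyaura coupling with 12 (PdCl2(dppf), aq NaOH, THF/DMF, 50 °C) should then give the racemic amide, rac-(6E)-3-ethenyl-N,N,3,7,11-pentamethyldodeca-6,10-dienamide F2. Preparative chromatography on a polysaccharide chiral stationary phase (supercritical CO2/MeOH) would separate the unwanted (3S,6E)-3-ethenyl-N,N,3,7,11-pentamethyldodeca-6,10-dienamide F3 from the (3R)-enantiomer. The fallback comes back to the route at compound 13.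

**Step 7.** The aryllithium may deprotonate the amide alpha to the carbonyl instead of adding, or attack may be slow because the carbonyl sits next to the neopentyl-type C2–C3 unit. The fallback sets out from compound 13. Partial reduction with LiAlH(OEt)3 (Et2O, 0 °C) should give the aldehyde (3R,6E)-3-ethenyl-3,7,11-trimethyldodeca-6,10-dienal F4. Addition of aryllithium 17 (THF, −78 °C) should give the benzylic alcohol (3R,6E)-1-[2,4-bis(methoxymethoxy)phenyl]-3-ethenyl-3,7,11-trimethyldodeca-6,10-dien-1-ol F5 as a mixture of C1 epimers. Oxidation with Dess–Martin periodinane (CH2Cl2, NaHCO3, rt) removes the temporary stereocentre, and the fallback comes back to the route at compound 19.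

**Step 2.** The conjugated diene of 2 or of ketene N,O-acetal 4 may oligomerize thermally, or methanol may be eliminated to a triene, before the sigmatropic shift occurs. The fallback sets out from compound 1 and reverses the order of reduction and rearrangement. Eschenmoser–Claisen rearrangement of the enynol 1 with 3 (toluene, 110 °C) should pass through N,N-dimethyl-1-{[(2E)-3-methylpent-2-en-4-yn-1-yl]oxy}ethen-1-amine F6, not isolated, to racemic 3-ethynyl-N,N,3-trimethylpent-4-enamide F7. Its semi-hydrogenation (H2, Pd/CaCO3 poisoned with Pb(OAc)2, quinoline, EtOAc) turns ethynyl into ethenyl and erases the stereocentre, and the fallback comes back to the route at compound 5.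

## Further compounds

F1 | step 5 | rac-5-(9-borabicyclo[3.3.1]nonan-9-yl)-3-ethenyl-N,N,3-trimethylpentanamide | C=CC(C)(CCB1C2CCCC1CCC2)CC(=O)N(C)C
F2 | step 5 | rac-(6E)-3-ethenyl-N,N,3,7,11-pentamethyldodeca-6,10-dienamide | C=CC(C)(CC/C=C(\C)CCC=C(C)C)CC(=O)N(C)C
F3 | step 5 | (3S,6E)-3-ethenyl-N,N,3,7,11-pentamethyldodeca-6,10-dienamide | C=C[C@@](C)(CC/C=C(\C)CCC=C(C)C)CC(=O)N(C)C
F4 | step 7 | (3R,6E)-3-ethenyl-3,7,11-trimethyldodeca-6,10-dienal | C=C[C@](C)(CC/C=C(\C)CCC=C(C)C)CC=O
F5 | step 7 | (3R,6E)-1-[2,4-bis(methoxymethoxy)phenyl]-3-ethenyl-3,7,11-trimethyldodeca-6,10-dien-1-ol (C1 epimers) | C=C[C@](C)(CC/C=C(\C)CCC=C(C)C)CC(O)c1ccc(OCOC)cc1OCOC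
F6 | step 2 | N,N-dimethyl-1-{[(2E)-3-methylpent-2-en-4-yn-1-yl]oxy}ethen-1-amine | C=C(N(C)C)OC/C=C(C)/C#C
F7 | step 2 | rac-3-ethynyl-N,N,3-trimethylpent-4-enamide | C#CC(C)(C=C)CC(=O)N(C)C
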